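**Retrosynthetic overview**

- The aryl allyl ether C–O bond is cut last, giving 7-hydroxy-8-methoxycoumarin and a C10 epoxy diol (Mitsunobu etherification). The C5 carbinol is then corrected by Mitsunobu inversion.
- The oxirane comes from a hydroxyl-directed threo epoxidation of a (5R)-allylic alcohol, which sets C6. Inversion at C5 then gives the erythro (5S,6S) array of the target.
- The key C4–C5 bond is made by an enantioselective vinylogous Mukaiyama aldol between the silyl dienolate of ethyl 3-methylbut-2-enoate and 3-methylbut-2-enal. This step also delivers the (E)-trisubstituted alkene.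
- Ring order: the benzene ring is bought, the pyranone ring of the coumarin is closed first (formylation, then Wittig–lactonisation), and the oxirane is formed second, on the side chain before the fragments are joined.

Assumption: the (R,R)-bisphosphoramide of step 4 (two P=O units built on (R)-N,N′-dimethyl-1,1′-binaphthyl-2,2′-diamine, joined through MeN(CH2)5NMe) sends the dienolate to the Re face of the enal, as recalled for other conjugated aldehydes; if Mosher ester analysis of the aldol product shows the opposite, the (S,S)-catalyst is used.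

**Route**

Step 1
Reactants: 1 2-methoxybenzene-1,3-diol
Product: 3 2,4-dihydroxy-3-methoxybenzaldehyde, via aryl iminium chloride 2 (not isolated)
Conditions: POCl3 (1.2 equiv), DMF (1.5 equiv), MeCN, −10 °C → rt; then H2O, 50 °C
Reagents that add atoms: N,N-dimethylformamide, CN(C)C=O; water, O
Why: Vilsmeier–Haack formylation; the only strongly activated positions (ortho to one OH and para to the other) are equivalent in the symmetric diol, so a single aldehyde forms.

Step 2
Reactants: 3 2,4-dihydroxy-3-methoxybenzaldehyde; 4 ethyl (triphenyl-λ5-phosphanylidene)acetate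
Product: 7 7-hydroxy-8-methoxy-2H-chromen-2-one, via (E)-cinnamate ester 5 (not isolated), via (Z)-cinnamate ester 6 (not isolated)
Conditions: PhNEt2, reflux (ca. 215 °C), 4 h
Reagents that add atoms: none
Why: Wittig olefination followed by thermal E-to-Z isomerisation and lactonisation onto the ortho phenol closes the pyranone ring, and free phenols are tolerated.

Step 3
Reactants: 8 ethyl 3-methylbut-2-enoate
Product: 10 tert-butyl[(1-ethoxy-3-methylbuta-1,3-dien-1-yl)oxy]dimethylsilane, via lithium dienolate 9 (not isolated)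
Conditions: LiN(iPr)2 (1.1 equiv, commercial solution), THF, −78 °C; then tBuMe2SiCl, DMPU, −78 °C → rt
Reagents that add atoms: tert-butyldimethylsilyl chloride, CC(C)(C)[Si](C)(C)Cl
Why: Kinetic γ-deprotonation of the enoate and O-silylation give the silyl dienol ether (silyl ketene acetal formation); no stereocentre is made and the ketene acetal geometry has no consequence.

Step 4
Reactants: 10 tert-butyl[(1-ethoxy-3-methylbuta-1,3-dien-1-yl)oxy]dimethylsilane; 11 3-methylbut-2-enal
Product: 13 ethyl (2E,5R)-5-hydroxy-3,7-dimethylocta-2,6-dienoate, via trichlorosilyl ether 12 (not isolated)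
Conditions: SiCl4 (1.1 equiv), (R,R)-bisphosphoramide (2 mol %), iPr2NEt (10 mol %), CH2Cl2, −78 °C; then aq. NaHCO3, 0 °C
Reagents that add atoms: none
Why: Catalytic enantioselective vinylogous Mukaiyama aldol (Lewis-base-activated SiCl4); the dienolate attacks through its γ-carbon on the Re face of the enal, which sets C5 as R, and gives the E-enoate.

Step 5
Reactants: 13 ethyl (2E,5R)-5-hydroxy-3,7-dimethylocta-2,6-dienoate
Product: 14 ethyl (2E,5R)-5-[(2S)-3,3-dimethyloxiran-2-yl]-5-hydroxy-3-methylpent-2-enoate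
Conditions: mCPBA (1.1 equiv), NaHCO3, CH2Cl2, −10 → 0 °C
Reagents that add atoms: 3-chloroperoxybenzoic acid, OOC(=O)c1cccc(Cl)c1
Why: Hydroxyl-directed Prilezhaev epoxidation; allylic 1,3-strain from the cis methyl group holds the carbinol H in the alkene plane, so the hydrogen-bonded peracid gives the threo (5R,6S) epoxy alcohol (about 95:5 for this substitution pattern), and the electron-poor enoate alkene does not react.

Step 6
Reactants: 14 ethyl (2E,5R)-5-[(2S)-3,3-dimethyloxiran-2-yl]-5-hydroxy-3-methylpent-2-enoate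
Product: 15 (2E,5R)-5-[(2S)-3,3-dimethyloxiran-2-yl]-3-methylpent-2-ene-1,5-diol
Conditions: iBu2AlH (3.3 equiv), CH2Cl2, −78 °C; then aq. potassium sodium tartrate
Reagents that add atoms: none
Why: 1,2-Reduction of the enoate by the aluminium hydride gives the allylic alcohol; at −78 °C the epoxide and both stereocentres are untouched.

Step 7
Reactants: 15 (2E,5R)-5-[(2S)-3,3-dimethyloxiran-2-yl]-3-methylpent-2-ene-1,5-diol; 7 7-hydroxy-8-methoxy-2H-chromen-2-one
Product: 17 7-{[(2E,5R)-5-[(2S)-3,3-dimethyloxiran-2-yl]-5-hydroxy-3-methylpent-2-en-1-yl]oxy}-8-methoxy-2H-chromen-2-one, via primary alkoxyphosphonium phenoxide 16 (not isolated)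
Conditions: PPh3 (1.1 equiv), DIAD (1.1 equiv), THF, 0 °C → rt
Reagents that add atoms: none
Why: Mitsunobu etherification; the unhindered primary allylic alcohol is activated in preference to the hindered secondary one, the acidic coumarin phenol is a good partner, and the E alkene rules out cyclisation of the diol.

Step 8
Reactants: 17 7-{[(2E,5R)-5-[(2S)-3,3-dimethyloxiran-2-yl]-5-hydroxy-3-methylpent-2-en-1-yl]oxy}-8-methoxy-2H-chromen-2-one
Product: 19 (1S,3E)-1-[(2S)-3,3-dimethyloxiran-2-yl]-5-[(8-methoxy-2-oxo-2H-chromen-7-yl)oxy]-3-methylpent-3-en-1-yl 4-nitrobenzoate, via secondary alkoxyphosphonium carboxylate 18 (not isolated)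
Conditions: 4-O2NC6H4CO2H (1.5 equiv), PPh3 (1.5 equiv), DIAD (1.5 equiv), THF, 0 °C → rt
Reagents that add atoms: 4-nitrobenzoic acid, OC(=O)c1ccc(cc1)[N+](=O)[O-]
Why: Mitsunobu inversion with the acidic 4-nitrobenzoic acid; SN2 displacement of the activated oxygen turns the carbinol from R to S and so converts the threo into the erythro array, while the oxirane carbon keeps its S configuration.

Step 9
Reactants: 19 (1S,3E)-1-[(2S)-3,3-dimethyloxiran-2-yl]-5-[(8-methoxy-2-oxo-2H-chromen-7-yl)oxy]-3-methylpent-3-en-1-yl 4-nitrobenzoate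
Product: 20 7-{[(2E,5S)-5-[(2S)-3,3-dimethyloxiran-2-yl]-5-hydroxy-3-methylpent-2-en-1-yl]oxy}-8-methoxy-2H-chromen-2-one (CNP0166233.1)
Conditions: K2CO3 (0.3 equiv), MeOH, 0 °C, 1 h
Reagents that add atoms: none
Why: Base-catalysed transesterification (methanolysis) of the activated ester cleaves the acyl–oxygen bond, so the carbinol keeps its S configuration; the conditions are mild enough for the coumarin lactone and the oxirane.

**Compound list**

1 | 2-methoxybenzene-1,3-diol | COc1c(O)cccc1O | starting material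
2 | [(2,4-dihydroxy-3-methoxyphenyl)methylidene]dimethylammonium chloride | C[N+](C)=Cc1ccc(O)c(OC)c1O.[Cl-] | intermediate
3 | 2,4-dihydroxy-3-methoxybenzaldehyde | COc1c(O)ccc(C=O)c1O | intermediate
4 | ethyl (triphenyl-λ5-phosphanylidene)acetate | CCOC(=O)C=P(c1ccccc1)(c1ccccc1)c1ccccc1 | starting material
5 | ethyl (2E)-3-(2,4-dihydroxy-3-methoxyphenyl)prop-2-enoate | CCOC(=O)/C=C/c1ccc(O)c(OC)c1O | intermediate
6 | ethyl (2Z)-3-(2,4-dihydroxy-3-methoxyphenyl)prop-2-enoate | CCOC(=O)/C=C\c1ccc(O)c(OC)c1O | intermediate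
7 | 7-hydroxy-8-methoxy-2H-chromen-2-one | COc1c(O)ccc2ccc(=O)oc12 | intermediate
8 | ethyl 3-methylbut-2-enoate | CCOC(=O)C=C(C)C | starting material
9 | lithium 1-ethoxy-3-methylbuta-1,3-dien-1-olate | [Li+].CCOC([O-])=CC(C)=C | intermediate
10 | tert-butyl[(1-ethoxy-3-methylbuta-1,3-dien-1-yl)oxy]dimethylsilane (ketene acetal geometry not fixed) | CCOC(O[Si](C)(C)C(C)(C)C)=CC(C)=C | intermediate
11 | 3-methylbut-2-enal | CC(C)=CC=O | starting material
12 | ethyl (2E,5R)-3,7-dimethyl-5-[(trichlorosilyl)oxy]octa-2,6-dienoate | CCOC(=O)/C=C(\C)C[C@@H](O[Si](Cl)(Cl)Cl)C=C(C)C | intermediate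
13 | ethyl (2E,5R)-5-hydroxy-3,7-dimethylocta-2,6-dienoate | CCOC(=O)/C=C(\C)C[C@@H](O)C=C(C)C | intermediate
14 | ethyl (2E,5R)-5-[(2S)-3,3-dimethyloxiran-2-yl]-5-hydroxy-3-methylpent-2-enoate | CCOC(=O)/C=C(\C)C[C@@H](O)[C@@H]1OC1(C)C | intermediate
15 | (2E,5R)-5-[(2S)-3,3-dimethyloxiran-2-yl]-3-methylpent-2-ene-1,5-diol | OC/C=C(\C)C[C@@H](O)[C@@H]1OC1(C)C | intermediate
16 | {[(2E,5R)-5-[(2S)-3,3-dimethyloxiran-2-yl]-5-hydroxy-3-methylpent-2-en-1-yl]oxy}triphenylphosphonium 8-methoxy-2-oxo-2H-chromen-7-olate | COc1c([O-])ccc2ccc(=O)oc12.c1ccc(cc1)[P+](c1ccccc1)(c1ccccc1)OC/C=C(\C)C[C@@H](O)[C@@H]1OC1(C)C | intermediate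
17 | 7-{[(2E,5R)-5-[(2S)-3,3-dimethyloxiran-2-yl]-5-hydroxy-3-methylpent-2-en-1-yl]oxy}-8-methoxy-2H-chromen-2-one | COc1c(OC/C=C(\C)C[C@@H](O)[C@@H]2OC2(C)C)ccc2ccc(=O)oc12 | intermediate
18 | {[(1R,3E)-1-[(2S)-3,3-dimethyloxiran-2-yl]-5-[(8-methoxy-2-oxo-2H-chromen-7-yl)oxy]-3-methylpent-3-en-1-yl]oxy}triphenylphosphonium 4-nitrobenzoate | COc1c(OC/C=C(\C)C[C@@H](O[P+](c3ccccc3)(c3ccccc3)c3ccccc3)[C@@H]2OC2(C)C)ccc2ccc(=O)oc12.[O-]C(=O)c1ccc(cc1)[N+](=O)[O-] | intermediate
19 | (1S,3E)-1-[(2S)-3,3-dimethyloxiran-2-yl]-5-[(8-methoxy-2-oxo-2H-chromen-7-yl)oxy]-3-methylpent-3-en-1-yl 4-nitrobenzoate | COc1c(OC/C=C(\C)C[C@H](OC(=O)c3ccc(cc3)[N+](=O)[O-])[C@@H]2OC2(C)C)ccc2ccc(=O)oc12 | intermediate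
20 | 7-{[(2E,5S)-5-[(2S)-3,3-dimethyloxiran-2-yl]-5-hydroxy-3-methylpent-2-en-1-yl]oxy}-8-methoxy-2H-chromen-2-one | COc1c(OC/C=C(\C)C[C@H](O)[C@@H]2OC2(C)C)ccc2ccc(=O)oc12 | target

**Summary**

Total step count: 9. Longest linear sequence: 7 steps (steps 3 to 9, from 8 to 20); the coumarin branch (steps 1 and 2) joins at step 7.

Steps most likely to fail, each with a fallback:

Step 4 (enantioselectivity, E geometry and conversion of the vinylogous aldol with a β,β-disubstituted enal). The fallback sets out from 10 and 11 and comes back to the route at 13; it replaces asymmetric catalysis by a racemic aldol plus kinetic resolution. A BF3·OEt2-promoted vinylogous Mukaiyama aldol (CH2Cl2, −78 °C) gives racemic ethyl (2E)-5-hydroxy-3,7-dimethylocta-2,6-dienoate F1. Sharpless kinetic resolution (Ti(OiPr)4, L-(+)-diisopropyl tartrate, tBuOOH 0.65 equiv, 4 Å molecular sieves, CH2Cl2, −20 °C) then epoxidises the faster (5S)-enantiomer to ethyl (2E,5S)-5-[(2S)-3,3-dimethyloxiran-2-yl]-5-hydroxy-3-methylpent-2-enoate F2. The unreacted (5R)-alcohol 13 is recovered by chromatography; because the cis methyl group lowers the rate ratio, the run is taken past 60 % conversion.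

Step 7 (chemoselective etherification of the unprotected diol). The fallback sets out from 14 and comes back at 17; it uses a protecting group and a Williamson alkylation instead of the selective Mitsunobu reaction. tBuMe2SiCl and imidazole (DMF, rt) give ethyl (2E,5R)-5-[(tert-butyldimethylsilyl)oxy]-5-[(2S)-3,3-dimethyloxiran-2-yl]-3-methylpent-2-enoate F3. Reduction by iBu2AlH (CH2Cl2, −78 °C) gives (2E,5R)-5-[(tert-butyldimethylsilyl)oxy]-5-[(2S)-3,3-dimethyloxiran-2-yl]-3-methylpent-2-en-1-ol F4. CBr4 and PPh3 (CH2Cl2, 0 °C) give {[(1R,3E)-5-bromo-1-[(2S)-3,3-dimethyloxiran-2-yl]-3-methylpent-3-en-1-yl]oxy}(tert-butyl)dimethylsilane F5. Alkylation of phenol 7 (K2CO3, acetone, rt) gives 7-{[(2E,5R)-5-[(tert-butyldimethylsilyl)oxy]-5-[(2S)-3,3-dimethyloxiran-2-yl]-3-methylpent-2-en-1-yl]oxy}-8-methoxy-2H-chromen-2-one F6. Bu4NF buffered by AcOH (THF, 0 °C) frees 17.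

Step 8 (SN2 inversion at a hindered carbinol next to the oxirane). The fallback sets out from 17 and comes back at 20, bypassing 19; it replaces inversion by oxidation and chelation-controlled reduction. Dess–Martin periodinane (NaHCO3, CH2Cl2, 0 °C) gives 7-{[(2E)-5-[(2R)-3,3-dimethyloxiran-2-yl]-3-methyl-5-oxopent-2-en-1-yl]oxy}-8-methoxy-2H-chromen-2-one F7. Zn(BH4)2 (Et2O, −30 °C) chelates the carbonyl and oxirane oxygens and delivers hydride from the face away from the dimethyl-bearing carbon, giving the erythro alcohol 20 directly; the coumarin lactone is not reduced.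

**Further compounds**

F1 | step 4 | rac-ethyl (2E)-5-hydroxy-3,7-dimethylocta-2,6-dienoate | CCOC(=O)/C=C(\C)CC(O)C=C(C)C
F2 | step 4 | ethyl (2E,5S)-5-[(2S)-3,3-dimethyloxiran-2-yl]-5-hydroxy-3-methylpent-2-enoate | CCOC(=O)/C=C(\C)C[C@H](O)[C@@H]1OC1(C)C
F3 | step 7 | ethyl (2E,5R)-5-[(tert-butyldimethylsilyl)oxy]-5-[(2S)-3,3-dimethyloxiran-2-yl]-3-methylpent-2-enoate | CCOC(=O)/C=C(\C)C[C@@H](O[Si](C)(C)C(C)(C)C)[C@@H]1OC1(C)C
F4 | step 7 | (2E,5R)-5-[(tert-butyldimethylsilyl)oxy]-5-[(2S)-3,3-dimethyloxiran-2-yl]-3-methylpent-2-en-1-ol | OC/C=C(\C)C[C@@H](O[Si](C)(C)C(C)(C)C)[C@@H]1OC1(C)C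
F5 | step 7 | {[(1R,3E)-5-bromo-1-[(2S)-3,3-dimethyloxiran-2-yl]-3-methylpent-3-en-1-yl]oxy}(tert-butyl)dimethylsilane | BrC/C=C(\C)C[C@@H](O[Si](C)(C)C(C)(C)C)[C@@H]1OC1(C)C
F6 | step 7 | 7-{[(2E,5R)-5-[(tert-butyldimethylsilyl)oxy]-5-[(2S)-3,3-dimethyloxiran-2-yl]-3-methylpent-2-en-1-yl]oxy}-8-methoxy-2H-chromen-2-one | COc1c(OC/C=C(\C)C[C@@H](O[Si](C)(C)C(C)(C)C)[C@@H]2OC2(C)C)ccc2ccc(=O)oc12
F7 | step 8 | 7-{[(2E)-5-[(2R)-3,3-dimethyloxiran-2-yl]-3-methyl-5-oxopent-2-en-1-yl]oxy}-8-methoxy-2H-chromen-2-one | COc1c(OC/C=C(\C)CC(=O)[C@@H]2OC2(C)C)ccc2ccc(=O)oc12
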